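I start from a small charge: what remains of partner B once the substrate has taken its share.

    substrate + partner B → open intermediate (k1 = 1.3 M⁻¹ h⁻¹, Ea1 = 61.0 kJ mol⁻¹)
    partner B + partner A → second intermediate (k2 = 0.046 M⁻¹ h⁻¹, Ea2 = 89.0 kJ mol⁻¹)
    open intermediate + second intermediate → target (k3 = 2.0 M⁻¹ h⁻¹, Ea3 = 64.0 kJ mol⁻¹)
    second intermediate → side product (k4 = 0.025 h⁻¹, Ea4 = 102 kJ mol⁻¹)
    (constants at 35 °C)

| flask | substrate | partner A | partner B | temperature | time | remark |
|---|---|---|---|---|---|---|
| larch | 1.0 M | 1.00 equiv | 1.80 equiv | 5 °C | 3.0 d |  |
| maple | 1.0 M | 1.00 equiv | 1.80 equiv | 20 °C | 3.0 d |  |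
| alder | 1.0 M | 1.00 equiv | 1.80 equiv |  | 3.0 d | at 35 °C until 15 h, from then on at 5 °C |
| cedar | 1.0 M | 1.00 equiv | 1.80 equiv | 35 °C | 3.0 d |  |

- the list of constants is for 35 °C, to be carried to other temperatures by the activation energies

- the flask with the highest amount of target, in percent of the substrate charged ("all alike" if they lie within 1.5 percentage points) (larch / maple / alder / cedar / all alike)
- final target, as a percentage of the substrate charged, in larch
- final target, as a percentage of the substrate charged, in maple
- final target, as a percentage of the substrate charged, in alder
- final target, as a percentage of the substrate charged, in cedar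

In the first instants of larch, at 5 °C, step 1 uses partner B 92 times as fast as step 2 does. The substrate's first half-life there is 3.86 h, shorter than the 3.0 d of the run. So I expect the substrate to become open intermediate early, leaving a spare b = 0.800 M of partner B beside a = 1.00 M of partner A.

That is the crossing: step 2, with a smaller constant than step 3, now takes over as the rate-limiting step, and the spare partner B is the limiting reagent of this second stage. In the middle of the run, second intermediate meets two fates. At cedar's 35 °C, with open intermediate reckoned down to a − b, step 3 still beats step 4 by a factor of 16.0, and step 4 has the higher activation energy, so I count each second intermediate as target. Target x then follows dx/dt = k(a − x)(b − x), with k the constant of step 2.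

Temperature and time enter together, so I carry the dose θ, the constant of step 2 at each temperature times the time spent there, summed over the legs. At 5 °C the constant is 0.00109 M⁻¹ h⁻¹, which gives larch θ = 0.0782 M⁻¹. With E = exp(−(a − b)θ), the reckoned target is ab(1 − E)/(a − bE), and its ceiling is b.

For larch I then reckon 5.84%. Cedar has θ = 3.31 M⁻¹, for which I reckon 66.0%. Alder's hot leg carries ten times the dose of its cold leg, so its θ = 0.752 M⁻¹ gives 35.8%. I do not reckon maple, but it runs the same time as cedar at 20 °C, colder, so I place it below cedar. My choice is cedar.

The forecast names cedar, with 6.1%, 30%, 37% and 64.5% for larch, maple, alder and cedar, on the ground that “the slow, strongly temperature-dependent B + A step sets the target yield”; it stands above my larch and below my cedar.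

The simulation gives cedar as highest, with 6.01%, 29.6%, 36.0% and 64.5% for larch, maple, alder and cedar.

Larch has not come to rest: at 3.00 d it still holds 93.8% open intermediate and 40.9% of its partner B. Ten times the time means a dose of 0.782 M⁻¹, which I reckon as 36.7% target. The run gives 36.5%, still below the ceiling of 80.0%.

The neighbour that reads larch at 8.0 d has θ = 0.209 M⁻¹, so I expect 14.0%. The run gives 14.1%.

The rate constants come from no measurement; the flask was simulated.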